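**Plan**
- Retrosynthesis: the six phenol silyl ethers come off last. Before that the styryl C–aryl bond is cut (Heck), then C3=C4 of the six-membered ring C1–C2–C3–C4–C5–C8 (enyne metathesis), then C1–C2 (aldol, oxidation), the C7–aryl and C6–aryl bonds (two cuprate additions) and the C5–alkyne bond (Sonogashira).
- Enabling feature: the ring alkene C3=C4 carries a second alkene on C4. This 1,3-diene (C3=C4–CH=CH2) is the pattern left by joining an ethynyl group on C5 to an acryloyl alkene on C1 of the cyclopentanone ring C8–C1–C7–C6–C5.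
- Forward: the five-membered ring is bought as (R)-4-silyloxycyclopent-2-enone. The alkyne (C5), the resorcinol aryl (C6), the catechol aryl (C7) and the acryloyl unit (C1) are added in that order. The six-membered ring closes in step 9 to give the bicyclo[3.2.1]octene; the styryl arm and desilylation follow.
- Stereochemistry: the silyloxy centre directs the C6 aryl anti and is then eliminated. The C6 aryl directs the C7 aryl anti and holds the C5 alkyne trans by equilibration. C1 is a labile 2-acyl ketone centre and is fixed by the ring closure, which only its C1/C5-cis epimer can undergo.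

Key step: step 9

Remarks on the chemistry:
- Atom labels C1–C8 are those of the bicyclo[3.2.1]octane core of the target (C1, C5 bridgeheads; C2 enone carbonyl; C3=C4; C6 resorcinol-bearing; C7 catechol-bearing; C8 bridging ketone) and are kept for the monocyclic intermediates.
- ArR = 3,5-bis(tert-butyldimethylsilyloxy)phenyl; ArC = 3,4-bis(tert-butyldimethylsilyloxy)phenyl; TBS = tert-butyldimethylsilyl; TMS = trimethylsilyl.
- Assumption: the 2-acyl ketone carbon C1 of 19 epimerises through its enol at 70 °C without added base.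

**Step 1**
Reactants: 1 5-bromobenzene-1,3-diol
Product: 2 1-bromo-3,5-bis(tert-butyldimethylsilyloxy)benzene
Conditions: TBSCl (2.3 equiv), imidazole, DMF, rt
Reagents that add atoms: tert-butyldimethylsilyl chloride, CC(C)(C)[Si](C)(C)Cl
Why: Imidazole-promoted O-silylation of both phenols; the aryl silyl ethers are inert to lithium–bromine exchange, cuprate chemistry and the metal-catalysed steps and can be removed together by fluoride at the end.

**Step 2**
Reactants: 3 4-bromobenzene-1,2-diol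
Product: 4 4-bromo-1,2-bis(tert-butyldimethylsilyloxy)benzene
Conditions: TBSCl (2.3 equiv), imidazole, DMF, rt
Reagents that add atoms: tert-butyldimethylsilyl chloride, CC(C)(C)[Si](C)(C)Cl
Why: The same O-silylation; masking the catechol also prevents its oxidation and its chelation of copper, ruthenium and palladium later on.

**Step 3**
Reactants: 5 (R)-4-(tert-butyldimethylsilyloxy)cyclopent-2-en-1-one
Product: 6 (R)-4-(tert-butyldimethylsilyloxy)-2-iodocyclopent-2-en-1-one
Conditions: I2, pyridine, CH2Cl2, 0 °C → rt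
Reagents that add atoms: iodine, II
Why: α-Iodination of the enone by the I2/pyridine protocol (conjugate addition of pyridine, iodination of the enolate, E1cB loss of pyridine) is standard for 4-silyloxycyclopentenones and leaves the silyloxy stereocentre (future C7) untouched.

**Step 4**
Reactants: 6 (R)-4-(tert-butyldimethylsilyloxy)-2-iodocyclopent-2-en-1-one; 7 ethynyltrimethylsilane
Product: 8 (R)-4-(tert-butyldimethylsilyloxy)-2-[(trimethylsilyl)ethynyl]cyclopent-2-en-1-one
Conditions: PdCl2(PPh3)2 (3 mol%), CuI (6 mol%), i-Pr2NH, THF, 0 °C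
Reagents that add atoms: none
Why: Sonogashira coupling of the electron-poor alkenyl iodide runs at 0 °C, so the base-sensitive β-silyloxy enone survives, and it places alkyne carbon C4 on the future C5 without any enolate alkynylation.

**Step 5**
Reactants: 8 (R)-4-(tert-butyldimethylsilyloxy)-2-[(trimethylsilyl)ethynyl]cyclopent-2-en-1-one; 2 1-bromo-3,5-bis(tert-butyldimethylsilyloxy)benzene
Product: 12 (4S,5S)-4-ArR-5-[(trimethylsilyl)ethynyl]cyclopent-2-en-1-one, via aryllithium 9 (not isolated), via lithium diarylcuprate 10 (not isolated), via silyloxy ketone 11 (not isolated)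
Conditions: 2 (2.2 equiv), n-BuLi, THF, −78 °C; CuI, −78 → −30 °C; 8, −78 °C; aq NH4Cl; then DBU, CH2Cl2, −20 °C
Reagents that add atoms: none
Why: Conjugate addition of the lithium diarylcuprate occurs at C6 anti to the neighbouring silyloxy group (steric approach control, reliable for 4-silyloxycyclopentenones), and DBU then effects E1cB loss of silanol from β-silyloxy ketone 11 to give the C1=C7 enone while the acidic C5–H equilibrates so that the alkyne sits trans to the C6 aryl.

**Step 6**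
Reactants: 12 (4S,5S)-4-ArR-5-[(trimethylsilyl)ethynyl]cyclopent-2-en-1-one; 4 4-bromo-1,2-bis(tert-butyldimethylsilyloxy)benzene; 13 acrolein
Product: 17 (2S,3S,4S,5S)-3-ArC-4-ArR-2-(1-hydroxyprop-2-en-1-yl)-5-[(trimethylsilyl)ethynyl]cyclopentan-1-one (both carbinol epimers), via aryllithium 14 (not isolated), via lithium diarylcuprate 15 (not isolated), via lithium enolate 16 (not isolated)
Conditions: 4 (2.2 equiv), n-BuLi, THF, −78 °C; CuI, −78 → −30 °C; 12, −78 °C; then 13, −78 °C; aq NH4Cl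
Reagents that add atoms: none
Why: Conjugate addition of the second diarylcuprate takes place at C7 anti to the C6 aryl, and the regiodefined enolate 16 is trapped at C1 by 1,2-addition to acrolein (three-component conjugate addition–aldol coupling); the configurations at C1 and at the carbinol carbon do not matter because the carbinol is oxidised and C1 becomes labile in step 8.

**Step 7**
Reactants: 17 (2S,3S,4S,5S)-3-ArC-4-ArR-2-(1-hydroxyprop-2-en-1-yl)-5-[(trimethylsilyl)ethynyl]cyclopentan-1-one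
Product: 18 (2S,3S,4S,5S)-3-ArC-4-ArR-5-ethynyl-2-(1-hydroxyprop-2-en-1-yl)cyclopentan-1-one (both carbinol epimers)
Conditions: AgNO3 (10 mol%), acetone/H2O, rt, dark
Reagents that add atoms: none
Why: Silver-catalysed protodesilylation of the alkynylsilane (through the silver acetylide, neutral medium) frees the terminal alkyne without touching the aryl silyl ethers, the aldol or the base-sensitive C5–H.

**Step 8**
Reactants: 18 (2S,3S,4S,5S)-3-ArC-4-ArR-5-ethynyl-2-(1-hydroxyprop-2-en-1-yl)cyclopentan-1-one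
Product: 19 (2S,3S,4S,5S)-3-ArC-4-ArR-5-ethynyl-2-(prop-2-enoyl)cyclopentan-1-one (acryloyl trans to the C7 aryl; in equilibrium with its enol)
Conditions: Dess–Martin periodinane, NaHCO3, CH2Cl2, 0 °C; filtered through a short silica pad and used at once
Reagents that add atoms: none
Why: Dess–Martin oxidation of the allylic β-hydroxy ketone gives the 1,3-diketone under buffered, non-basic conditions that spare the C5 stereocentre and the terminal alkyne; the product is a 2-acyl ketone that interconverts with its enol and its C1 epimer.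

**Step 9**
Reactants: 19 (2S,3S,4S,5S)-3-ArC-4-ArR-5-ethynyl-2-(prop-2-enoyl)cyclopentan-1-one
Product: 21 (1R,5S,6S,7S)-7-ArC-6-ArR-4-ethenylbicyclo[3.2.1]oct-3-ene-2,8-dione, via cis-diketone epimer 20 (not isolated)
Conditions: second-generation Hoveyda–Grubbs catalyst RuCl2(H2IMes)(=CH-C6H4-2-O-i-Pr) (10 mol%), ethene (1 atm), toluene (0.005 M), 70 °C
Reagents that add atoms: ethene, C=C (methylene exchange only; the net change is an isomerisation)
Why: The ruthenium methylidene, kept alive by ethene, adds to the terminal C4≡CH bond, and the resulting vinylcarbene on C4 undergoes ring-closing metathesis with the acryloyl alkene, which forms C3=C4, leaves CH=CH2 on C4 and regenerates the methylidene. The closest known reaction type is ruthenium-catalysed ring-closing metathesis of 1,7-enynes with a terminal alkyne under ethene, which gives 1-vinylcyclohexenes. The six-membered ring C1–C2–C3–C4–C5–C8 closes in the exo mode, the terminal alkyne carbon staying outside the ring as the vinyl CH. The only new stereocentre, C1, is controlled by the ring itself: the three-atom bridge can span C1 and C5 only when they are cis, C5 is fixed with its alkyne trans to the C6 aryl, and C1 of 19 epimerises through the enol to 20, which is drained by the irreversible closure (Curtin–Hammett funnel). The step needs exo over endo closure and ring closure over alkyne oligomerisation, which the terminal alkyne, high dilution and ethene atmosphere favour; it also needs C5 to keep its configuration, which the neutral medium secures because only the far more acidic diketone carbon C1 enolises.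

**Step 10**
Reactants: 21 (1R,5S,6S,7S)-7-ArC-6-ArR-4-ethenylbicyclo[3.2.1]oct-3-ene-2,8-dione; 4 4-bromo-1,2-bis(tert-butyldimethylsilyloxy)benzene
Product: 22 (1R,5S,6S,7S)-7-ArC-6-ArR-4-[(E)-2-ArC-ethenyl]bicyclo[3.2.1]oct-3-ene-2,8-dione
Conditions: Pd(P(t-Bu)3)2 (5 mol%), Cy2NMe, 1,4-dioxane, 60 °C
Reagents that add atoms: none
Why: Mizoroki–Heck reaction: the arylpalladium bromide formed by oxidative addition of 4 to zerovalent palladium inserts the only monosubstituted alkene with the aryl group at the terminal carbon, and syn β-hydride elimination gives the E-styryl group in conjugation with the dienone; the bulky, electron-rich phosphine lets the electron-rich aryl bromide react at moderate temperature.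

**Step 11**
Reactants: 22 (1R,5S,6S,7S)-7-ArC-6-ArR-4-[(E)-2-ArC-ethenyl]bicyclo[3.2.1]oct-3-ene-2,8-dione
Product: 23 (1R,5S,6S,7S)-7-(3,4-dihydroxyphenyl)-6-(3,5-dihydroxyphenyl)-4-[(E)-2-(3,4-dihydroxyphenyl)ethenyl]bicyclo[3.2.1]oct-3-ene-2,8-dione (CNP0285027.2)
Conditions: Et3N·3HF, THF/MeCN, rt, argon
Reagents that add atoms: none
Why: Fluoride cleaves all six aryl Si–O bonds, and the weakly acidic amine–HF reagent avoids basic conditions under which the non-enolisable 1,3-diketone could undergo retro-Claisen opening and the catechols could oxidise.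

**Compound list**
1 | 5-bromobenzene-1,3-diol | Oc1cc(O)cc(Br)c1 | starting material
2 | 1-bromo-3,5-bis(tert-butyldimethylsilyloxy)benzene | CC(C)(C)[Si](C)(C)Oc1cc(Br)cc(O[Si](C)(C)C(C)(C)C)c1 | intermediate
3 | 4-bromobenzene-1,2-diol | Oc1ccc(Br)cc1O | starting material
4 | 4-bromo-1,2-bis(tert-butyldimethylsilyloxy)benzene | CC(C)(C)[Si](C)(C)Oc1ccc(Br)cc1O[Si](C)(C)C(C)(C)C | intermediate
5 | (R)-4-(tert-butyldimethylsilyloxy)cyclopent-2-en-1-one | O=C1C=C[C@H](O[Si](C)(C)C(C)(C)C)C1 | starting material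
6 | (R)-4-(tert-butyldimethylsilyloxy)-2-iodocyclopent-2-en-1-one | O=C1C(I)=C[C@H](O[Si](C)(C)C(C)(C)C)C1 | intermediate
7 | ethynyltrimethylsilane | C#C[Si](C)(C)C | starting material
8 | (R)-4-(tert-butyldimethylsilyloxy)-2-[(trimethylsilyl)ethynyl]cyclopent-2-en-1-one | O=C1C(C#C[Si](C)(C)C)=C[C@H](O[Si](C)(C)C(C)(C)C)C1 | intermediate
9 | [3,5-bis(tert-butyldimethylsilyloxy)phenyl]lithium | [Li]c1cc(O[Si](C)(C)C(C)(C)C)cc(O[Si](C)(C)C(C)(C)C)c1 | intermediate
10 | lithium bis[3,5-bis(tert-butyldimethylsilyloxy)phenyl]cuprate | [Li+].[Cu-](c1cc(O[Si](C)(C)C(C)(C)C)cc(O[Si](C)(C)C(C)(C)C)c1)c1cc(O[Si](C)(C)C(C)(C)C)cc(O[Si](C)(C)C(C)(C)C)c1 | intermediate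
11 | (3S,4R)-3-[3,5-bis(tert-butyldimethylsilyloxy)phenyl]-4-(tert-butyldimethylsilyloxy)-2-[(trimethylsilyl)ethynyl]cyclopentan-1-one (epimers at C2, the future C5) | O=C1C(C#C[Si](C)(C)C)[C@@H](c2cc(O[Si](C)(C)C(C)(C)C)cc(O[Si](C)(C)C(C)(C)C)c2)[C@H](O[Si](C)(C)C(C)(C)C)C1 | intermediate
12 | (4S,5S)-4-[3,5-bis(tert-butyldimethylsilyloxy)phenyl]-5-[(trimethylsilyl)ethynyl]cyclopent-2-en-1-one | O=C1[C@H](C#C[Si](C)(C)C)[C@@H](c2cc(O[Si](C)(C)C(C)(C)C)cc(O[Si](C)(C)C(C)(C)C)c2)C=C1 | intermediate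
13 | acrolein (prop-2-enal) | C=CC=O | starting material
14 | [3,4-bis(tert-butyldimethylsilyloxy)phenyl]lithium | [Li]c1ccc(O[Si](C)(C)C(C)(C)C)c(O[Si](C)(C)C(C)(C)C)c1 | intermediate
15 | lithium bis[3,4-bis(tert-butyldimethylsilyloxy)phenyl]cuprate | [Li+].[Cu-](c1ccc(O[Si](C)(C)C(C)(C)C)c(O[Si](C)(C)C(C)(C)C)c1)c1ccc(O[Si](C)(C)C(C)(C)C)c(O[Si](C)(C)C(C)(C)C)c1 | intermediate
16 | lithium enolate (C8–O, C8=C1) of the conjugate adduct, 3-ArC-4-ArR-5-[(trimethylsilyl)ethynyl]cyclopent-1-en-1-olate, aryls trans, alkyne trans to ArR | [Li]OC1=C[C@@H](c3ccc(O[Si](C)(C)C(C)(C)C)c(O[Si](C)(C)C(C)(C)C)c3)[C@H](c2cc(O[Si](C)(C)C(C)(C)C)cc(O[Si](C)(C)C(C)(C)C)c2)[C@H]1C#C[Si](C)(C)C | intermediate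
17 | (2S,3S,4S,5S)-3-[3,4-bis(tert-butyldimethylsilyloxy)phenyl]-4-[3,5-bis(tert-butyldimethylsilyloxy)phenyl]-2-(1-hydroxyprop-2-en-1-yl)-5-[(trimethylsilyl)ethynyl]cyclopentan-1-one (both carbinol epimers) | C=CC(O)[C@H]1C(=O)[C@H](C#C[Si](C)(C)C)[C@@H](c2cc(O[Si](C)(C)C(C)(C)C)cc(O[Si](C)(C)C(C)(C)C)c2)[C@@H]1c3ccc(O[Si](C)(C)C(C)(C)C)c(O[Si](C)(C)C(C)(C)C)c3 | intermediate
18 | (2S,3S,4S,5S)-3-[3,4-bis(tert-butyldimethylsilyloxy)phenyl]-4-[3,5-bis(tert-butyldimethylsilyloxy)phenyl]-5-ethynyl-2-(1-hydroxyprop-2-en-1-yl)cyclopentan-1-one (both carbinol epimers) | C=CC(O)[C@H]1C(=O)[C@H](C#C)[C@@H](c2cc(O[Si](C)(C)C(C)(C)C)cc(O[Si](C)(C)C(C)(C)C)c2)[C@@H]1c3ccc(O[Si](C)(C)C(C)(C)C)c(O[Si](C)(C)C(C)(C)C)c3 | intermediate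
19 | (2S,3S,4S,5S)-3-[3,4-bis(tert-butyldimethylsilyloxy)phenyl]-4-[3,5-bis(tert-butyldimethylsilyloxy)phenyl]-5-ethynyl-2-(prop-2-enoyl)cyclopentan-1-one (acryloyl trans to the C7 aryl) | C=CC(=O)[C@H]1C(=O)[C@H](C#C)[C@@H](c2cc(O[Si](C)(C)C(C)(C)C)cc(O[Si](C)(C)C(C)(C)C)c2)[C@@H]1c3ccc(O[Si](C)(C)C(C)(C)C)c(O[Si](C)(C)C(C)(C)C)c3 | intermediate
20 | (2R,3S,4S,5S)-3-[3,4-bis(tert-butyldimethylsilyloxy)phenyl]-4-[3,5-bis(tert-butyldimethylsilyloxy)phenyl]-5-ethynyl-2-(prop-2-enoyl)cyclopentan-1-one (acryloyl cis to the alkyne; the epimer that closes) | C=CC(=O)[C@@H]1C(=O)[C@H](C#C)[C@@H](c2cc(O[Si](C)(C)C(C)(C)C)cc(O[Si](C)(C)C(C)(C)C)c2)[C@@H]1c3ccc(O[Si](C)(C)C(C)(C)C)c(O[Si](C)(C)C(C)(C)C)c3 | intermediate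
21 | (1R,5S,6S,7S)-7-[3,4-bis(tert-butyldimethylsilyloxy)phenyl]-6-[3,5-bis(tert-butyldimethylsilyloxy)phenyl]-4-ethenylbicyclo[3.2.1]oct-3-ene-2,8-dione | O=C1C=C(C=C)[C@H]2C(=O)[C@@H]1[C@@H](c3ccc(O[Si](C)(C)C(C)(C)C)c(O[Si](C)(C)C(C)(C)C)c3)[C@@H]2c3cc(O[Si](C)(C)C(C)(C)C)cc(O[Si](C)(C)C(C)(C)C)c3 | intermediate
22 | (1R,5S,6S,7S)-7-[3,4-bis(tert-butyldimethylsilyloxy)phenyl]-4-{(E)-2-[3,4-bis(tert-butyldimethylsilyloxy)phenyl]ethenyl}-6-[3,5-bis(tert-butyldimethylsilyloxy)phenyl]bicyclo[3.2.1]oct-3-ene-2,8-dione | O=C1C=C(/C=C/c3ccc(O[Si](C)(C)C(C)(C)C)c(O[Si](C)(C)C(C)(C)C)c3)[C@H]2C(=O)[C@@H]1[C@@H](c3ccc(O[Si](C)(C)C(C)(C)C)c(O[Si](C)(C)C(C)(C)C)c3)[C@@H]2c3cc(O[Si](C)(C)C(C)(C)C)cc(O[Si](C)(C)C(C)(C)C)c3 | intermediate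
23 | (1R,5S,6S,7S)-7-(3,4-dihydroxyphenyl)-6-(3,5-dihydroxyphenyl)-4-[(E)-2-(3,4-dihydroxyphenyl)ethenyl]bicyclo[3.2.1]oct-3-ene-2,8-dione | O=C1C=C(/C=C/c2ccc(O)c(O)c2)[C@H]2C(=O)[C@@H]1[C@@H](c1ccc(O)c(O)c1)[C@@H]2c1cc(O)cc(O)c1 | target

Total steps: 11. Longest linear sequence: 9 steps (5 → 23, steps 3 to 11).

**Steps most likely to fail**

Step 9. The closure may stall or go astray in several ways. The terminal alkyne can oligomerise or close in the endo mode, and the vinylcarbene may be slow to engage the electron-poor acryloyl alkene. The enol of 19 can add through oxygen to the acryloyl group or hold ruthenium as a chelate. Slow epimerisation at C5 would erode the facial selection. Fallback (sets out from 18, returns at 21): the alkyne is taken out of the metathesis. Semihydrogenation of 18 (H2, Pd/CaCO3 poisoned with Pb(OAc)2, quinoline, EtOAc) gives the 5-vinyl aldol F1. Dess–Martin oxidation gives the 2-acryloyl-5-vinyl diketone F2, which equilibrates with its C1 epimer F3. Diene ring-closing metathesis with the second-generation Grubbs catalyst RuCl2(H2IMes)(PCy3)(=CHPh) in toluene at 70 °C forms the same C3=C4 bond with loss of ethene and gives the 4-unsubstituted bicyclic enedione F4. CH2=CHMgBr with CuI (cat.) and TMSCl in THF at −78 °C adds the vinyl group to C4 and delivers the silyl enol ether F5. Saegusa–Ito dehydrogenation with Pd(OAc)2 in MeCN restores C3=C4 and gives 21.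

Step 5. The amidine base may isomerise the material during the elimination: propargyl-to-allenyl isomerisation at C5, and migration of the new double bond towards the C6 aryl with loss of the C6 stereocentre. Fallback (sets out from 11, returns at 12): 11 is isolated after the cuprate step and stirred in AcOH/THF/H2O. At rt this cleaves only the secondary alkyl silyl ether and gives the β-hydroxy ketone F6; aryl silyl ethers and the alkynylsilane are stable to dilute acid. At 60 °C the same medium dehydrates F6 through the enol to 12 without any amine base, and C5 settles trans by the same enol.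

Step 6. Proton transfer from the acidic C5–H to the cuprate or to the enolate before trapping would leave the conjugate addition incomplete or scramble the enolate, and acrolein may polymerise or react in the 1,4 sense. Fallback (sets out from 12, returns at 17): cuprate 15 is added to 12 in the presence of TMSCl, which traps the regiodefined enolate at once as the silyl enol ether F7. F7 is isolated and then undergoes a Mukaiyama aldol addition to acrolein (BF3·OEt2, CH2Cl2, −78 °C) to give 17.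

**Further compounds**
F1 | step 9 | 5-ethenyl analogue of 18: 3-ArC-4-ArR-5-ethenyl-2-(1-hydroxyprop-2-en-1-yl)cyclopentan-1-one, ring configuration as in 18 | C=CC(O)[C@H]1C(=O)[C@H](C=C)[C@@H](c2cc(O[Si](C)(C)C(C)(C)C)cc(O[Si](C)(C)C(C)(C)C)c2)[C@@H]1c3ccc(O[Si](C)(C)C(C)(C)C)c(O[Si](C)(C)C(C)(C)C)c3
F2 | step 9 | 5-ethenyl analogue of 19: 3-ArC-4-ArR-5-ethenyl-2-(prop-2-enoyl)cyclopentan-1-one, acryloyl trans to the C7 aryl | C=CC(=O)[C@H]1C(=O)[C@H](C=C)[C@@H](c2cc(O[Si](C)(C)C(C)(C)C)cc(O[Si](C)(C)C(C)(C)C)c2)[C@@H]1c3ccc(O[Si](C)(C)C(C)(C)C)c(O[Si](C)(C)C(C)(C)C)c3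
F3 | step 9 | C1 epimer of F2, acryloyl cis to the 5-ethenyl group | C=CC(=O)[C@@H]1C(=O)[C@H](C=C)[C@@H](c2cc(O[Si](C)(C)C(C)(C)C)cc(O[Si](C)(C)C(C)(C)C)c2)[C@@H]1c3ccc(O[Si](C)(C)C(C)(C)C)c(O[Si](C)(C)C(C)(C)C)c3
F4 | step 9 | 7-ArC-6-ArR-bicyclo[3.2.1]oct-3-ene-2,8-dione, ring configuration as in 21, no substituent on C4 | O=C1C=C[C@H]2C(=O)[C@@H]1[C@@H](c3ccc(O[Si](C)(C)C(C)(C)C)c(O[Si](C)(C)C(C)(C)C)c3)[C@@H]2c3cc(O[Si](C)(C)C(C)(C)C)cc(O[Si](C)(C)C(C)(C)C)c3
F5 | step 9 | 7-ArC-6-ArR-4-ethenyl-2-(trimethylsilyloxy)bicyclo[3.2.1]oct-2-en-8-one, both C4 epimers | C[Si](C)(C)OC1=CC(C=C)[C@H]2C(=O)[C@@H]1[C@@H](c3ccc(O[Si](C)(C)C(C)(C)C)c(O[Si](C)(C)C(C)(C)C)c3)[C@@H]2c3cc(O[Si](C)(C)C(C)(C)C)cc(O[Si](C)(C)C(C)(C)C)c3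
F6 | step 5 | (3S,4R)-3-[3,5-bis(tert-butyldimethylsilyloxy)phenyl]-4-hydroxy-2-[(trimethylsilyl)ethynyl]cyclopentan-1-one, epimers at C2 | O=C1C(C#C[Si](C)(C)C)[C@@H](c2cc(O[Si](C)(C)C(C)(C)C)cc(O[Si](C)(C)C(C)(C)C)c2)[C@H](O)C1
F7 | step 6 | trimethylsilyl enol ether corresponding to enolate 16: 3-ArC-4-ArR-1-(trimethylsilyloxy)-5-[(trimethylsilyl)ethynyl]cyclopent-1-ene | C[Si](C)(C)OC1=C[C@@H](c3ccc(O[Si](C)(C)C(C)(C)C)c(O[Si](C)(C)C(C)(C)C)c3)[C@H](c2cc(O[Si](C)(C)C(C)(C)C)cc(O[Si](C)(C)C(C)(C)C)c2)[C@H]1C#C[Si](C)(C)C
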